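The data are calculated for an exercise; scatter was added.

The charged ratio of reagent to starting material is the number I watch in these flasks, and one short integration over the two steps of the second substrate turns it into an estimate of the cross product.

all flasks: starting material 0.10 M
- Wednesday's: reagent 0.097 M; second substrate 0.050 M; run made earlier
- Saturday's: reagent 0.17 M; second substrate 0.050 M; run made earlier
- zeta: reagent 0.120 M; second substrate 0.0500 M; time 8.0 h
- gamma: reagent 0.240 M; second substrate 0.0500 M; time 8.0 h

| run | time / h | side product / % | cross product / % | target / % | starting material / % |
|---|---|---|---|---|---|
| Wednesday's | 0.417 | 0 | 20.5 | 12.6 | 65.3 |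
| Wednesday's | 0.833 | 6.4 | 25.0 | 17.3 | 52.6 |
| Wednesday's | 1.50 | 12.9 | 23.6 | 22.8 | 40.6 |
| Wednesday's | 3.00 | 26.3 | 25.1 | 24.5 | 25.9 |
| Wednesday's | 6.00 | 38.9 | 25.7 | 23.3 | 13.0 |
| Saturday's | 0.500 | 4.1 | 17.1 | 23.5 | 55.7 |
| Saturday's | 1.33 | 16.2 | 17.2 | 33.1 | 29.9 |
| Saturday's | 2.50 | 27.9 | 19.3 | 38.9 | 15.6 |
| Saturday's | 4.00 | 33.5 | 18.1 | 41.3 | 7.3 |
| Saturday's | 6.00 | 38.1 | 16.6 | 38.4 | 3.8 |

(standard deviation of a reading: 1 percentage point)

- percentages count the starting material that a species holds: one side product counts as two
- the numbers in the tables scatter by 1 percentage point (one standard deviation)
- on the list of suspects stand: starting material + reagent -> target; 2 reagent -> self-condensation product; second substrate + reagent -> second product; starting material + second substrate -> cross product; starting material + target -> side product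

* which of these there is most of at the end, counted by the starting material in it, zeta (starting material / cross product / target / side product)
* which of these there is most of at the end, counted by the starting material in it, gamma (starting material / cross product / target / side product)
* amount of the one of these that there is most of at the end, in percent of the starting material charged, zeta
* amount of the one of these that there is most of at the end, in percent of the starting material charged, gamma

In the first instants the second substrate is the fast partner: Wednesday's run already reads 20.5 % of cross product at 0.417 h. It takes starting material and reagent in the rate ratio s·c(starting material)/c(reagent), with s the selectivity factor. If s is one and I take these two steps by themselves, both concentrations fall in proportion, their logarithms integrate alike, and within this reckoning the ratio stays as charged; the target step also consumes both, so this is an estimate. The second substrate is then shared in the charged proportion. That gives the toll, the percent of starting material ending as cross product: c(second substrate)/(c(starting material)+c(reagent)), for zeta 22.7 % and for gamma 14.7 %. The same formula gives 25.4 % for Wednesday's run, which reads 25.7 % at 6.00 h, and 18.5 % for Saturday's, which reads 18.1 % at 4.00 h.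

In the middle, target forms and side product follows it: Wednesday's side product reads 12.9 % at 1.50 h. At the end the contest is target against side product. At ratio 0.970, Wednesday's last readings are 38.9 % of side product and 23.3 % of target; at ratio 1.70, Saturday's stand level at 38.1 % and 38.4 %. Zeta, at 1.20, lies between, so I expect side product to lead. Gamma, at 2.40, lies beyond, so I expect target to lead. A line through those target readings gives 28.1 % for zeta and, extrapolated, 52.9 % for gamma. Allowing 6.50 % of starting material in zeta, the balance leaves 42.7 % of side product there.

The forecast gives side product at 45 % for zeta and target at 45 % for gamma, “so target narrowly leads”, a gamma figure lower than mine.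

    starting material + reagent → target (k = 5.61 M⁻¹ h⁻¹)
    2 reagent → self-condensation product (k = 0.853 M⁻¹ h⁻¹)
    second substrate + reagent → second product (k = 24.0 M⁻¹ h⁻¹)
    starting material + second substrate → cross product (k = 23.9 M⁻¹ h⁻¹)
    starting material + target → side product (k = 5.34 M⁻¹ h⁻¹)

Zeta ends with side product at 43.7 % and cross product at 22.7 %, and gamma with target at 50.7 %. In zeta, target is made 2.90 times as fast as it is used up at 0.827 h, but that ratio has fallen to 0.730 at 8.00 h, while the second-product step has 94 % of its turnover behind it by 0.800 h. In the neighbour charged with 0.17 M of starting material, the toll reckons to 17.2 % against 17.7 % of cross product, and at ratio 0.706 side product ends at 60.3 %.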